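## Structural features

The target is an achiral, mirror-symmetric trimeric acylphloroglucinol. A central hexasubstituted benzene (ring A: C1 butanoyl, C2/C4/C6 hydroxyl) carries CH2 bridges at C3 and C5, each ending at C1' of an identical hexasubstituted outer ring (rings B and C: C2' OH, C3' butanoyl, C4' OH, C5' CH3, C6' OCH3). There is no stereocentre, so no stereocentres adjoin and only constitution has to be controlled. All eighteen ring carbons are substituted; seven of the nine ring oxygens are free phenols, six of them chelated to an ortho acyl group. The fragile elements are the two diarylmethane bridges between electron-rich phenols (a phenoxide ortho or para to a bridge can expel an ortho-quinone methide and scramble the bridges; strong acid can cleave them by ipso protonation), the oxidation-prone polyphenol, and the enolisable ring A ketone in protected intermediates. The real difficulty is regiochemical: in each outer ring exactly one of three oxygens is a methyl ether, and it must be the one lying between the bridge carbon C1' and the C-methyl carbon C5'. The key step exploits that C5'(CH3)–C6'(OCH3) is an intact 1-methoxypropyne unit, which can be inserted between C4' and C1' of a four-membered ring that already holds C1'–C2'–C3'–C4' and the C2' oxygen. Because rings B and C are identical, this can be done in two directions at once on a ring A scaffold.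

## Logic of the disconnections

22 ⇒ 21. The three ring A O–CH2Ph bonds are cut. Ring A stays etherified to the end because a ring A phenoxide is what would set the bridges in motion. The forward step must be a neutral hydrogenolysis that spares three aryl ketones and two diarylmethane carbons.

21 ⇒ 19 + 20. The two C3'–C(=O) bonds are cut. C3' is the only unsubstituted aromatic carbon of 19, flanked by two hydroxyls and para to the methoxy group, so the site of acylation needs no control. The outer rings are left with one ring hydrogen, which is what a cyclobutenone CH2 delivers. The forward acylation must run cold enough that benzyl ethers and bridges survive the Lewis acid.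

19 ⇒ 18. Two aryl O–Si bonds and one enol O–Si bond are cut. One operation frees both C2' hydroxyls and returns the ring A ketone; no carbon changes. The forward step needs buffered fluoride so that no phenoxide or enolate persists.

18 ⇒ 13 + 2 × 17 (key disconnection). In each outer ring C4'–C5' and C6'–C1' are cut, which excises the C5'/C6' pair as 17 and leaves C1'–C4' as a four-membered ring. Two hexasubstituted benzene rings become two small rings on one scaffold, and the methyl ether no longer has to be chosen among three oxygens. The forward step must bond the methyl-bearing alkyne carbon to C4' and the methoxy-bearing carbon to C1', and every vinylketene must be captured by 17.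

17 ⇒ 14 + 15. The C(sp)–CH3 bond is cut and the triple bond is traced to an acetal by twofold elimination. Both precursors are bulk chemicals. The forward step must alkylate the acetylide on carbon in the medium in which it is made.

13 ⇒ 10 + 2 × 12. In each four-membered ring C1'–C4' and C2'–C3' are cut. This leaves two siloxyalkyne arms (C1'≡C2') and the two-carbon unit 12, two molecules of which arise from one molecule of 11 by thermal cycloreversion. The forward cycloaddition must join the nucleophilic alkyne carbon C1' to the carbonyl carbon of 12.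

10 ⇒ 7 (through 8 and 9). The C2'–O bonds are cut, then O–Si. Only a terminal alkyne remains on each arm. This is the one strongly basic step, and it dictates that the ring A ketone be masked beforehand.

7 ⇒ 6. The enol O–Si bond is cut. The mask costs one step to put on and none to remove, since it falls in 18 ⇒ 19. The forward step must enolise the hindered ketone without touching the terminal alkynes.

6 ⇒ 5. The two CH2–C(sp) bonds are cut, giving a bis(benzylic bromide) and an ethynyl nucleophile. The forward sp3–sp coupling must tolerate the ketone and must not isomerise the product to an allene.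

5 ⇒ 4 ⇒ 3. C–Br goes back to C–OH and then to CH=O; these are functional-group changes only. The forward steps need aldehyde-selective hydride delivery beside the hindered ketone and a neutral bromination.

3 ⇒ 2. Three O–CH2Ph bonds are cut. The forward step must alkylate three chelated, acidic phenols on oxygen and not on carbon.

2 ⇒ 1. The two C–CHO bonds are cut, leaving commercial 1. The forward step is a twofold formylation at the only two free positions of the ring.

## Other disconnections considered

Alternative 1: The cut is C1–C6 of ring A. Ring A is unravelled into a 3,5,7-trioxo ester held as the pyranone A1, whose C3 and C5 carry the two finished, benzyl-protected outer-ring CH2 groups and whose C6 carries the 2-oxopentyl chain. In the forward key step Mg(OMe)2 in methanol opens the lactone, the carbanion between the two ketones attacks the new ester, and the Claisen product aromatises to A2.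
- In favour: the competing aldol closure would have to create a quaternary carbon that cannot aromatise, so the mode of closure is on its side. The outer rings arrive with their butanoyl groups, so no late acylation is needed. A2 is one hydrogenolysis from 22; on the endgame this alternative is better than the chosen plan, which needs three steps.
- Against: the key step builds the one ring that can be bought as 1. The C5'/C6' pattern still has to be solved in a separate synthesis of the outer-ring unit. A1 needs two different bond formations at pyranone C3 (nucleophilic) and C5 (not nucleophilic). Methoxide on a polycarbonyl chain invites retro-Claisen cleavage.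
- Comparison: structurally the chosen plan attacks the rings where the difficulty lies. Mechanistically this is polar and basic against neutral and pericyclic. Both are free of stereochemical issues (equal). Step economy is better after the key step and clearly worse before it.

Alternative 2: The cut is C1–C2, C3–C4 and C5–C6 of ring A, giving two molecules of the ynol ether A3 and one of the alkoxy ynone A4. In the forward key step [Rh(cod)2]BF4 with BINAP trimerises them to A5, and one global hydrogenolysis would give 22.
- In favour: convergence is the highest of all plans. Three bonds and a hexasubstituted ring form in one catalytic, neutral step. On paper the step count is the best, and the one-step endgame is better than that of the chosen plan.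
- Against: it needs a 2:1 cross-selection between two alkynes and strict head-to-tail orientation of all three, whereas homotrimers of A3 and regioisomers are the expected competitors. Three internal alkynes giving a hexasubstituted benzene is the sterically hardest case. Benzyl ynol ethers rearrange to ketenes on mild warming. Ring A is again the purchasable part, and A3 presupposes a complete outer ring.
- Comparison: selectivity would rest on the catalyst, whereas in the chosen plan it rests on the built-in polarity of ketene and ynol ether. Stereochemistry is equally absent. Step economy is better on paper; the risk is much higher.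

Alternative 3: The cut is C1'–C2' and C3'–C4' in both outer rings, giving the ring A bis(β-keto ester) A6 and two molecules of A7. In the forward key step the γ-carbanions (C1') of the twofold dianion of A6 are acylated by the ester group of A7 (present as its enolate). Each triketo ester then closes C3' onto the C4' ester and aromatises to A8. Methylation at C6' and hydrogenolysis would follow.
- In favour: it shares the two-directional, ring A-centred logic of the chosen plan and can branch from the same bromide 5 (equal on both counts). It brings in the C3' butanoyl group during ring formation, so no acylation of the assembled trimer is needed; on that point it is better than the chosen plan.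
- Against: acylation of a substituted γ-carbanion by a β-keto ester enolate competes with proton transfer and must succeed twice on one molecule. The ring A ketone would need the same masking. A8 has three free hydroxyls per outer ring, so the C6' methyl ether must be made selectively on a base-sensitive, doubly bridged polyphenol, which is the very problem the chosen plan avoids.
- Comparison: both plans build rings B and C. This one is polyanionic and strongly basic; the chosen one is neutral and thermal. Step economy is comparable (two steps after the key step against three). Regiochemical security is lower.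

Key step: step 10

Remarks on the chemistry:
- Assumption: from step 6 to step 11 the ring A butanoyl ketone is carried as its tert-butyldimethylsilyl enol ether (drawn Z, the isomer that soft enolisation should favour). This is a spectator change only: the carbon skeletons of the key-step precursor 13 and product 18 are unchanged, and the geometry is erased in step 11.
- Naming of the cyclobutenone arms: each four-membered ring is joined to the bridging CH2 through its sp2 α-carbon, i.e. it is a (4-oxo-2-triisopropylsiloxycyclobut-1-en-1-yl)methyl group (a 2-substituted 3-siloxycyclobut-2-enone). Locants that place the attachment on the sp3 ring carbon describe an isomer that cannot give the C6'–C1' bond.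
- Bond count in the key step: the C3'–C4' bond is not new. It is broken in the first ring opening and re-formed in the 6π closure, so the new skeletal bonds are C4'–C5' and C6'–C1', twice.
- Ketene source: diketene 11 cracks thermally to two molecules of ketene 12 and nothing else, so one molecule of 11 supplies the two C2 units that the two arms of 10 take up; an excess is used in practice.

## Steps

Step 1
Reactants: 1 1-(2,4,6-trihydroxyphenyl)butan-1-one
Product: 2 5-butanoyl-2,4,6-trihydroxybenzene-1,3-dicarbaldehyde
Conditions: Cl2CHOMe (5 equiv), TiCl4, CH2Cl2, 0 → 23 °C; then H2O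
Reagents that add atoms: dichloromethyl methyl ether, COC(Cl)Cl; water, O
Why: Rieche formylation; each of the two free ring positions is activated by two ortho and one para oxygen, so twofold substitution by the TiCl4-activated chloromethyl ether is expected, and hydrolysis of the α-chloro ethers releases the aldehydes.

Step 2
Reactants: 2 5-butanoyl-2,4,6-trihydroxybenzene-1,3-dicarbaldehyde
Product: 3 2,4,6-tris(benzyloxy)-5-butanoylbenzene-1,3-dicarbaldehyde
Conditions: BnBr (4 equiv), K2CO3, n-Bu4NI (cat.), DMF, 60 °C
Reagents that add atoms: benzyl bromide, BrCc1ccccc1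
Why: Williamson etherification; the acidic chelated phenols react as potassium phenoxides, and a dipolar aprotic solvent with a potassium counter-ion favours attack through oxygen over dearomatising C-benzylation.

Step 3
Reactants: 3 2,4,6-tris(benzyloxy)-5-butanoylbenzene-1,3-dicarbaldehyde
Product: 4 1-[2,4,6-tris(benzyloxy)-3,5-bis(hydroxymethyl)phenyl]butan-1-one
Conditions: NaBH4 (1 equiv), THF–MeOH, −20 → 0 °C
Reagents that add atoms: none
Why: Chemoselective borohydride reduction; the aldehydes are intrinsically far more electrophilic than the di-ortho-substituted, twisted aryl alkyl ketone, which should remain at low temperature.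

Step 4
Reactants: 4 1-[2,4,6-tris(benzyloxy)-3,5-bis(hydroxymethyl)phenyl]butan-1-one
Product: 5 1-[2,4,6-tris(benzyloxy)-3,5-bis(bromomethyl)phenyl]butan-1-one
Conditions: CBr4, PPh3, CH2Cl2, 0 °C; used without storage
Reagents that add atoms: carbon tetrabromide, BrC(Br)(Br)Br
Why: Appel bromination; it is neutral, so the electron-rich benzylic system and the benzyl ethers never see HBr.

Step 5
Reactants: 5 1-[2,4,6-tris(benzyloxy)-3,5-bis(bromomethyl)phenyl]butan-1-one
Product: 6 1-[2,4,6-tris(benzyloxy)-3,5-di(prop-2-yn-1-yl)phenyl]butan-1-one
Conditions: HC≡CMgBr (4 equiv), ZnBr2 (4 equiv), THF, 0 °C; then 5, PdCl2[(2-Ph2PC6H4)2O] (5 mol %), 23 °C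
Reagents that add atoms: ethynylmagnesium bromide, C#C[Mg]Br
Why: Negishi benzyl–alkynyl coupling; the benzylic C–Br bonds add to zerovalent palladium and the ethynyl group is transferred from zinc. The organozinc tolerates the ketone, and the non-basic medium should avoid propargyl-to-allenyl isomerisation.

Step 6
Reactants: 6 1-[2,4,6-tris(benzyloxy)-3,5-di(prop-2-yn-1-yl)phenyl]butan-1-one
Product: 7 (Z)-1-(tert-butyldimethylsiloxy)-1-[2,4,6-tris(benzyloxy)-3,5-di(prop-2-yn-1-yl)phenyl]but-1-ene
Conditions: t-BuMe2SiOTf, Et3N, CH2Cl2, 0 → 23 °C
Reagents that add atoms: tert-butyldimethylsilyl trifluoromethanesulfonate, CC(C)(C)[Si](C)(C)OS(=O)(=O)C(F)(F)F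
Why: Soft enolisation (silyl triflate and tertiary amine) to the silyl enol ether; it masks the only enolisable, organolithium-sensitive carbonyl before step 7 and leaves terminal alkynes and benzyl ethers untouched.

Step 7
Reactants: 7 (Z)-1-(tert-butyldimethylsiloxy)-1-[2,4,6-tris(benzyloxy)-3,5-di(prop-2-yn-1-yl)phenyl]but-1-ene
Product: 10 (Z)-1-(tert-butyldimethylsiloxy)-1-[2,4,6-tris(benzyloxy)-3,5-bis[3-(triisopropylsiloxy)prop-2-yn-1-yl]phenyl]but-1-ene, via dilithium diacetylide 8 (not isolated), via dilithium bis(ynolate) 9 (not isolated)
Conditions: n-BuLi (2.1 equiv), THF, −78 °C; LiOOt-Bu (from t-BuOOH and LiN(SiMe3)2), −78 → 0 °C; i-Pr3SiOTf, −78 → 0 °C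
Reagents that add atoms: lithium tert-butyl peroxide, [Li+].[O-]OC(C)(C)C; triisopropylsilyl trifluoromethanesulfonate, CC(C)[Si](C(C)C)(C(C)C)OS(=O)(=O)C(F)(F)F
Why: Acetylide-to-ynolate oxidation followed by O-silylation, the established route from terminal alkynes to 1-siloxyalkynes. The terminal C–H is the kinetically most acidic site, the peroxide transfers electrophilic oxygen to the acetylide carbon, and the bulky silyl triflate silylates the ynolate on oxygen.

Step 8
Reactants: 10 (Z)-1-(tert-butyldimethylsiloxy)-1-[2,4,6-tris(benzyloxy)-3,5-bis[3-(triisopropylsiloxy)prop-2-yn-1-yl]phenyl]but-1-ene; 11 diketene (4-methylideneoxetan-2-one)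
Product: 13 (Z)-1-(tert-butyldimethylsiloxy)-1-[2,4,6-tris(benzyloxy)-3,5-bis[(4-oxo-2-triisopropylsiloxycyclobut-1-en-1-yl)methyl]phenyl]but-1-ene, via ketene 12 (not isolated)
Conditions: 11 (3 equiv) cracked at 550 °C (quartz tube, N2 carrier); stream of 12 led directly into 10, CH2Cl2, 0 → 23 °C
Reagents that add atoms: none
Why: Flash pyrolysis of 11 is a clean [2+2] cycloreversion to two molecules of 12, which adds to each electron-rich siloxyalkyne by the known ketene–siloxyalkyne [2+2] cycloaddition that gives 3-siloxycyclobutenones. The nucleophilic, carbon-substituted alkyne terminus (C1') bonds to the ketene carbonyl carbon (C4') and the siloxy carbon (C2') to the ketene CH2 (C3'), which fixes the 2-arylmethyl-3-siloxy pattern.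

Step 9
Reactants: 14 2-chloro-1,1-dimethoxyethane; 15 iodomethane
Product: 17 1-methoxyprop-1-yne, via sodium methoxyacetylide 16 (not isolated)
Conditions: NaNH2 (3 equiv), liq. NH3, −33 °C; then MeI, −33 °C; distillation
Reagents that add atoms: none
Why: Twofold base-induced elimination (methanol, then HCl) from the chloroacetal gives the alkoxyacetylide, which is methylated on carbon by SN2 in the same medium; this is the standard preparation of 1-alkoxyalkynes.

Step 10
Reactants: 13 (Z)-1-(tert-butyldimethylsiloxy)-1-[2,4,6-tris(benzyloxy)-3,5-bis[(4-oxo-2-triisopropylsiloxycyclobut-1-en-1-yl)methyl]phenyl]but-1-ene; 17 1-methoxyprop-1-yne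
Product: 18 (Z)-1-(tert-butyldimethylsiloxy)-1-[2,4,6-tris(benzyloxy)-3,5-bis[(4-hydroxy-6-methoxy-5-methyl-2-triisopropylsiloxyphenyl)methyl]phenyl]but-1-ene
Conditions: 17 (6 equiv), PhMe (0.02 M in 13), 100 °C, sealed tube
Reagents that add atoms: none
Why: Each 3-siloxycyclobutenone opens thermally (4π, cleaving C3'–C4') to a siloxy vinylketene. The ketene C=C then adds 17 in a polar [2+2]: the nucleophilic methyl-bearing alkyne carbon bonds to the ketene carbonyl carbon (C4'–C5') and the methoxy-bearing carbon to the former α-carbon (C6'–C1'), giving a 4-vinylcyclobutenone. This reopens (4π) to a dienylketene, and rings B and C are each closed by a thermal 6π disrotatory electrocyclisation that re-forms C3'–C4'; tautomerisation of the cyclohexadienone gives the C4' phenol. The closest known reaction is the Danheiser benzannulation of cyclobutenones, 3-siloxy ones included, with alkoxy- and siloxyalkynes, run here on two arms of one scaffold. No stereocentre is created. The step needs regiocontrol in the [2+2], which the polarisation of the ynol ether and the electrophilicity of the ketene carbonyl carbon secure, so that methoxy ends up next to C1' and methyl next to C4'. It also needs each vinylketene to be captured by the alkyne and not by a phenol already formed, which the large excess of 17 and high dilution are meant to secure. Ring A, fully substituted and carrying only ethers, and the enol silyl ether are bystanders under neutral thermolysis.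

Step 11
Reactants: 18 (Z)-1-(tert-butyldimethylsiloxy)-1-[2,4,6-tris(benzyloxy)-3,5-bis[(4-hydroxy-6-methoxy-5-methyl-2-triisopropylsiloxyphenyl)methyl]phenyl]but-1-ene
Product: 19 1-[2,4,6-tris(benzyloxy)-3,5-bis[(2,4-dihydroxy-6-methoxy-5-methylphenyl)methyl]phenyl]butan-1-one
Conditions: n-Bu4NF (3.3 equiv), AcOH (3.3 equiv), THF, 0 °C, under argon
Reagents that add atoms: none
Why: Fluoride-induced Si–O cleavage removes both aryl silyl ethers and the enol silyl ether, which returns the ring A ketone. Acetic acid protonates phenoxides and the enolate as they form, so the bridges and the electron-rich resorcinol rings are not exposed to base.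

Step 12
Reactants: 19 1-[2,4,6-tris(benzyloxy)-3,5-bis[(2,4-dihydroxy-6-methoxy-5-methylphenyl)methyl]phenyl]butan-1-one; 20 butanoyl chloride
Product: 21 1-[2,4,6-tris(benzyloxy)-3,5-bis[(3-butanoyl-2,4-dihydroxy-6-methoxy-5-methylphenyl)methyl]phenyl]butan-1-one
Conditions: 20 (2.4 equiv), TiCl4, CH2Cl2, −40 → 0 °C; then cold 1 M HCl
Reagents that add atoms: none
Why: Friedel–Crafts C-acylation; C3' is the only unsubstituted aromatic carbon in the molecule and is activated by two ortho hydroxyls and a para methoxy group. The titanium phenoxides formed in the flask should deliver the acyl chloride to that carbon at low temperature, and the product is stabilised as a chelated ortho-hydroxy ketone.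

Step 13
Reactants: 21 1-[2,4,6-tris(benzyloxy)-3,5-bis[(3-butanoyl-2,4-dihydroxy-6-methoxy-5-methylphenyl)methyl]phenyl]butan-1-one
Product: 22 1-[3,5-bis[(3-butanoyl-2,4-dihydroxy-6-methoxy-5-methylphenyl)methyl]-2,4,6-trihydroxyphenyl]butan-1-one
Conditions: H2 (1 atm), Pd/C, EtOAc, 23 °C
Reagents that add atoms: none
Why: Hydrogenolysis of the three aryl benzyl ethers under neutral conditions. The chelated aryl ketones and the diarylmethane carbons should not be reduced at atmospheric pressure, and no base or acid is present that could move the bridges in the free polyphenol.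

## Compound list

1 | 1-(2,4,6-trihydroxyphenyl)butan-1-one | CCCC(=O)c1c(O)cc(O)cc1O | starting material
2 | 5-butanoyl-2,4,6-trihydroxybenzene-1,3-dicarbaldehyde | CCCC(=O)c1c(O)c(C=O)c(O)c(C=O)c1O | intermediate
3 | 2,4,6-tris(benzyloxy)-5-butanoylbenzene-1,3-dicarbaldehyde | CCCC(=O)c1c(OCc2ccccc2)c(C=O)c(OCc2ccccc2)c(C=O)c1OCc1ccccc1 | intermediate
4 | 1-[2,4,6-tris(benzyloxy)-3,5-bis(hydroxymethyl)phenyl]butan-1-one | CCCC(=O)c1c(OCc2ccccc2)c(CO)c(OCc2ccccc2)c(CO)c1OCc1ccccc1 | intermediate
5 | 1-[2,4,6-tris(benzyloxy)-3,5-bis(bromomethyl)phenyl]butan-1-one | CCCC(=O)c1c(OCc2ccccc2)c(CBr)c(OCc2ccccc2)c(CBr)c1OCc1ccccc1 | intermediate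
6 | 1-[2,4,6-tris(benzyloxy)-3,5-di(prop-2-yn-1-yl)phenyl]butan-1-one | CCCC(=O)c1c(OCc2ccccc2)c(CC#C)c(OCc2ccccc2)c(CC#C)c1OCc1ccccc1 | intermediate
7 | (Z)-1-(tert-butyldimethylsiloxy)-1-[2,4,6-tris(benzyloxy)-3,5-di(prop-2-yn-1-yl)phenyl]but-1-ene | CC/C=C(\O[Si](C)(C)C(C)(C)C)c1c(OCc2ccccc2)c(CC#C)c(OCc2ccccc2)c(CC#C)c1OCc1ccccc1 | intermediate
8 | dilithium diacetylide of 7 (both terminal alkyne carbons lithiated) | CC/C=C(\O[Si](C)(C)C(C)(C)C)c1c(OCc2ccccc2)c(CC#C[Li])c(OCc2ccccc2)c(CC#C[Li])c1OCc1ccccc1 | intermediate (not isolated)
9 | dilithium bis(ynolate) (both arms CH2–C≡C–OLi) | CC/C=C(\O[Si](C)(C)C(C)(C)C)c1c(OCc2ccccc2)c(CC#CO[Li])c(OCc2ccccc2)c(CC#CO[Li])c1OCc1ccccc1 | intermediate (not isolated)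
10 | (Z)-1-(tert-butyldimethylsiloxy)-1-[2,4,6-tris(benzyloxy)-3,5-bis[3-(triisopropylsiloxy)prop-2-yn-1-yl]phenyl]but-1-ene | CC/C=C(\O[Si](C)(C)C(C)(C)C)c1c(OCc2ccccc2)c(CC#CO[Si](C(C)C)(C(C)C)C(C)C)c(OCc2ccccc2)c(CC#CO[Si](C(C)C)(C(C)C)C(C)C)c1OCc1ccccc1 | intermediate
11 | diketene (4-methylideneoxetan-2-one) | C=C1CC(=O)O1 | starting material
12 | ketene | C=C=O | intermediate (not isolated)
13 | (Z)-1-(tert-butyldimethylsiloxy)-1-[2,4,6-tris(benzyloxy)-3,5-bis[(4-oxo-2-triisopropylsiloxycyclobut-1-en-1-yl)methyl]phenyl]but-1-ene | CC/C=C(\O[Si](C)(C)C(C)(C)C)c1c(OCc2ccccc2)c(CC2=C(O[Si](C(C)C)(C(C)C)C(C)C)CC2=O)c(OCc2ccccc2)c(CC2=C(O[Si](C(C)C)(C(C)C)C(C)C)CC2=O)c1OCc1ccccc1 | intermediate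
14 | 2-chloro-1,1-dimethoxyethane (chloroacetaldehyde dimethyl acetal) | COC(CCl)OC | starting material
15 | iodomethane | CI | starting material
16 | sodium methoxyacetylide | [Na+].[C-]#COC | intermediate (not isolated)
17 | 1-methoxyprop-1-yne | CC#COC | intermediate
18 | (Z)-1-(tert-butyldimethylsiloxy)-1-[2,4,6-tris(benzyloxy)-3,5-bis[(4-hydroxy-6-methoxy-5-methyl-2-triisopropylsiloxyphenyl)methyl]phenyl]but-1-ene | CC/C=C(\O[Si](C)(C)C(C)(C)C)c1c(OCc2ccccc2)c(Cc2c(O[Si](C(C)C)(C(C)C)C(C)C)cc(O)c(C)c2OC)c(OCc2ccccc2)c(Cc2c(O[Si](C(C)C)(C(C)C)C(C)C)cc(O)c(C)c2OC)c1OCc1ccccc1 | intermediate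
19 | 1-[2,4,6-tris(benzyloxy)-3,5-bis[(2,4-dihydroxy-6-methoxy-5-methylphenyl)methyl]phenyl]butan-1-one | CCCC(=O)c1c(OCc2ccccc2)c(Cc2c(O)cc(O)c(C)c2OC)c(OCc2ccccc2)c(Cc2c(O)cc(O)c(C)c2OC)c1OCc1ccccc1 | intermediate
20 | butanoyl chloride | CCCC(Cl)=O | starting material
21 | 1-[2,4,6-tris(benzyloxy)-3,5-bis[(3-butanoyl-2,4-dihydroxy-6-methoxy-5-methylphenyl)methyl]phenyl]butan-1-one | CCCC(=O)c1c(OCc2ccccc2)c(Cc2c(O)c(C(=O)CCC)c(O)c(C)c2OC)c(OCc2ccccc2)c(Cc2c(O)c(C(=O)CCC)c(O)c(C)c2OC)c1OCc1ccccc1 | intermediate
22 | 1-[3,5-bis[(3-butanoyl-2,4-dihydroxy-6-methoxy-5-methylphenyl)methyl]-2,4,6-trihydroxyphenyl]butan-1-one | CCCC(=O)c1c(O)c(Cc2c(O)c(C(=O)CCC)c(O)c(C)c2OC)c(O)c(Cc2c(O)c(C(=O)CCC)c(O)c(C)c2OC)c1O | target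

## Step count and least certain steps

Total: 13 steps. Longest linear sequence: 12 steps (1 to 22 through steps 1–8 and 10–13); step 9 is a one-step side branch.

Step 10 (key step). The most likely failure is capture of a vinylketene by a phenol of an already annulated arm of another molecule. This intermolecular ester formation leads to oligomers and is favoured because every molecule carries two ketene precursors. Slow opening of the donor-stabilised four-membered ring would add thermal loss of the silyl groups. The fallback gives up the two-directional annulation and joins finished outer rings to ring A; it sets out from 1 and comes back at 22. The purchasable natural product aspidinol F1, that is 1-(2,6-dihydroxy-4-methoxy-3-methylphenyl)butan-1-one, is aminomethylated at its only free ring position with dimethylmethyleneiminium iodide to the Mannich base F2. Heating 1 with two equivalents of F2 in dioxane expels dimethylamine, and the ortho-quinone methide so formed alkylates C3 and C5 of 1 to give 22 directly. The price is dependence on F1 for the methyl/methoxy pattern and a mono/bis product mixture to separate.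

Step 7. The propargylic CH2 is also benzylic, so proton transfer during or after acetylide formation can isomerise the alkyne to an allene. Oxidation of a hindered diacetylide may stall at one arm, and silylation of the ynolate may go to carbon. The fallback avoids all strong base and sets out from 5, coming back at 19. Stille coupling of 5 with tributyl(ethoxyethynyl)stannane and Pd(PPh3)4 should give the bis(1-ethoxyalkyne) F3, to which 12 adds as in step 8 to give the bis(3-ethoxycyclobutenone) F4. Cold dilute HCl in THF hydrolyses the vinylogous esters to the bis(cyclobutane-1,3-dione) F5 (drawn as its enol), and i-Pr3SiCl with Et3N silylates it on oxygen to the bis(3-siloxycyclobutenone) F6, with the ring A ketone free. F6 is heated with 17 under the conditions of step 10 to the annulated ketone F7, and n-Bu4NF/AcOH as in step 11 gives 19.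

Step 12. The Lewis acid may cleave the ring A benzyl ethers, especially the two chelated to the ketone, and the benzyl cation equivalents would then alkylate C3' in competition with the acyl chloride. Ipso protonation at C1' could also cut a bridge. The fallback is acid-free and sets out from 19, coming back at 21. N-Bromosuccinimide in MeCN at −20 °C brominates the only free position C3' of each outer ring to give the dibromide F8, and 20 with Et3N and DMAP esterifies all four phenols to the tetrabutanoate F9. n-BuLi at −100 °C then exchanges bromine for lithium, and each aryllithium takes the acyl group of a neighbouring ester (1,3 O-to-C shift of the anionic Fries type); K2CO3 in methanol removes the two remaining esters to give 21.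

Step 5. Metal exchange between the terminal alkyne product and the ethynylzinc reagent would allow a second benzylation and so oligomers from the bifunctional bromide; the labile trialkoxybenzyl bromide may also decompose before coupling. The fallback sets out from 3 and comes back at 6, bypassing 4 and 5. Ethynylmagnesium bromide adds to the two aldehydes, not to the hindered ketone, to give the bis(propargylic alcohol) F10 as a diastereomer mixture. Et3SiH with CF3CO2H in CH2Cl2 at −20 °C then removes both hydroxyls by ionic hydrogenation through the aryl-stabilised propargylic cations, giving 6.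

Step 8. Dimerisation of ketene back to 11 and its polymerisation may outrun addition to the hindered internal siloxyalkynes, and traces of acid carried over from the pyrolysis can strip the silyl groups. The fallback sets out from 10 and comes back at 13. Dichloroketene, made in the flask from trichloroacetyl chloride and Zn(Cu) in Et2O–DME, adds with the same orientation to give the bis(4,4-dichlorocyclobutenone) F11. Zn dust with AcOH and TMEDA in ethanol at 0 °C then removes the four chlorines to give 13.

## Further compounds

F1 | step 10 | aspidinol, 1-(2,6-dihydroxy-4-methoxy-3-methylphenyl)butan-1-one | CCCC(=O)c1c(O)c(C)c(OC)cc1O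
F2 | step 10 | 1-[3-[(dimethylamino)methyl]-2,6-dihydroxy-4-methoxy-5-methylphenyl]butan-1-one | CCCC(=O)c1c(O)c(C)c(OC)c(CN(C)C)c1O
F3 | step 7 | 1-[2,4,6-tris(benzyloxy)-3,5-bis(3-ethoxyprop-2-yn-1-yl)phenyl]butan-1-one | CCCC(=O)c1c(OCc2ccccc2)c(CC#COCC)c(OCc2ccccc2)c(CC#COCC)c1OCc1ccccc1
F4 | step 7 | 1-[2,4,6-tris(benzyloxy)-3,5-bis[(2-ethoxy-4-oxocyclobut-1-en-1-yl)methyl]phenyl]butan-1-one | CCCC(=O)c1c(OCc2ccccc2)c(CC2=C(OCC)CC2=O)c(OCc2ccccc2)c(CC2=C(OCC)CC2=O)c1OCc1ccccc1
F5 | step 7 | 1-[2,4,6-tris(benzyloxy)-3,5-bis[(2-hydroxy-4-oxocyclobut-1-en-1-yl)methyl]phenyl]butan-1-one (enol form of the bis(cyclobutane-1,3-dione)) | CCCC(=O)c1c(OCc2ccccc2)c(CC2=C(O)CC2=O)c(OCc2ccccc2)c(CC2=C(O)CC2=O)c1OCc1ccccc1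
F6 | step 7 | 1-[2,4,6-tris(benzyloxy)-3,5-bis[(4-oxo-2-triisopropylsiloxycyclobut-1-en-1-yl)methyl]phenyl]butan-1-one | CCCC(=O)c1c(OCc2ccccc2)c(CC2=C(O[Si](C(C)C)(C(C)C)C(C)C)CC2=O)c(OCc2ccccc2)c(CC2=C(O[Si](C(C)C)(C(C)C)C(C)C)CC2=O)c1OCc1ccccc1
F7 | step 7 | 1-[2,4,6-tris(benzyloxy)-3,5-bis[(4-hydroxy-6-methoxy-5-methyl-2-triisopropylsiloxyphenyl)methyl]phenyl]butan-1-one | CCCC(=O)c1c(OCc2ccccc2)c(Cc2c(O[Si](C(C)C)(C(C)C)C(C)C)cc(O)c(C)c2OC)c(OCc2ccccc2)c(Cc2c(O[Si](C(C)C)(C(C)C)C(C)C)cc(O)c(C)c2OC)c1OCc1ccccc1
F8 | step 12 | 1-[2,4,6-tris(benzyloxy)-3,5-bis[(3-bromo-2,4-dihydroxy-6-methoxy-5-methylphenyl)methyl]phenyl]butan-1-one | CCCC(=O)c1c(OCc2ccccc2)c(Cc2c(O)c(Br)c(O)c(C)c2OC)c(OCc2ccccc2)c(Cc2c(O)c(Br)c(O)c(C)c2OC)c1OCc1ccccc1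
F9 | step 12 | tetrabutanoate of F8 (all four outer-ring hydroxyls as butanoyl esters) | CCCC(=O)c1c(OCc2ccccc2)c(Cc2c(OC(=O)CCC)c(Br)c(OC(=O)CCC)c(C)c2OC)c(OCc2ccccc2)c(Cc2c(OC(=O)CCC)c(Br)c(OC(=O)CCC)c(C)c2OC)c1OCc1ccccc1
F10 | step 5 | 1-[2,4,6-tris(benzyloxy)-3,5-bis(1-hydroxyprop-2-yn-1-yl)phenyl]butan-1-one (mixture of diastereomers) | CCCC(=O)c1c(OCc2ccccc2)c(C(O)C#C)c(OCc2ccccc2)c(C(O)C#C)c1OCc1ccccc1
F11 | step 8 | (Z)-1-(tert-butyldimethylsiloxy)-1-[2,4,6-tris(benzyloxy)-3,5-bis[(3,3-dichloro-4-oxo-2-triisopropylsiloxycyclobut-1-en-1-yl)methyl]phenyl]but-1-ene | CC/C=C(\O[Si](C)(C)C(C)(C)C)c1c(OCc2ccccc2)c(CC2=C(O[Si](C(C)C)(C(C)C)C(C)C)C(Cl)(Cl)C2=O)c(OCc2ccccc2)c(CC2=C(O[Si](C(C)C)(C(C)C)C(C)C)C(Cl)(Cl)C2=O)c1OCc1ccccc1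
A1 | alternative 1 | 4-hydroxy-6-(2-oxopentyl)-3,5-bis[[2,4-bis(benzyloxy)-3-butanoyl-6-methoxy-5-methylphenyl]methyl]-2H-pyran-2-one | CCCC(=O)CC1=C(Cc2c(OCc3ccccc3)c(C(=O)CCC)c(OCc3ccccc3)c(C)c2OC)C(O)=C(Cc2c(OCc3ccccc3)c(C(=O)CCC)c(OCc3ccccc3)c(C)c2OC)C(=O)O1
A2 | alternative 1 | 22 with the four outer-ring hydroxyls as benzyl ethers | CCCC(=O)c1c(O)c(Cc2c(OCc3ccccc3)c(C(=O)CCC)c(OCc3ccccc3)c(C)c2OC)c(O)c(Cc2c(OCc3ccccc3)c(C(=O)CCC)c(OCc3ccccc3)c(C)c2OC)c1O
A3 | alternative 2 | 1-[2,6-bis(benzyloxy)-3-[3-(benzyloxy)prop-2-yn-1-yl]-4-methoxy-5-methylphenyl]butan-1-one | CCCC(=O)c1c(OCc2ccccc2)c(C)c(OC)c(CC#COCc2ccccc2)c1OCc1ccccc1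
A4 | alternative 2 | 1-(benzyloxy)hex-1-yn-3-one | CCCC(=O)C#COCc1ccccc1
A5 | alternative 2 | hepta-O-benzyl ether of 22 | CCCC(=O)c1c(OCc2ccccc2)c(Cc2c(OCc3ccccc3)c(C(=O)CCC)c(OCc3ccccc3)c(C)c2OC)c(OCc2ccccc2)c(Cc2c(OCc3ccccc3)c(C(=O)CCC)c(OCc3ccccc3)c(C)c2OC)c1OCc1ccccc1
A6 | alternative 3 | dimethyl 5,5'-[2,4,6-tris(benzyloxy)-5-butanoyl-1,3-phenylene]bis(2-methyl-3-oxopentanoate) (epimer mixture) | CCCC(=O)c1c(OCc2ccccc2)c(CCC(=O)C(C)C(=O)OC)c(OCc2ccccc2)c(CCC(=O)C(C)C(=O)OC)c1OCc1ccccc1
A7 | alternative 3 | methyl 3-oxohexanoate | CCCC(=O)CC(=O)OC
A8 | alternative 3 | 6'-O-desmethyl analogue of 21 (three free hydroxyls on each outer ring) | CCCC(=O)c1c(OCc2ccccc2)c(Cc2c(O)c(C(=O)CCC)c(O)c(C)c2O)c(OCc2ccccc2)c(Cc2c(O)c(C(=O)CCC)c(O)c(C)c2O)c1OCc1ccccc1
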